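**Plan**

- Retrosynthesis: the C3–OMe bond is cut first (Ullmann etherification of a 3-bromoflavone). Then C2–C3 and C3–C4 are cut together, which removes C3 as a dibromocarbene carbon and contracts the pyranone to a 2-anisyl-3-silyloxybenzofuran.
- Enabling feature: ring C of the flavone (O1, C2 carrying the anisyl group, C3, the C4 carbonyl, C4a, C8a) is a 2-aryl-3-oxybenzofuran enlarged by one carbon, C3, which sits between the aryl-bearing and the oxygen-bearing carbon.
- The benzofuranone is cut at O1–C2 (phenoxide alkylation) and at the aryl–carbonyl bond (ortho acylation of 2,3,4,5-tetramethoxyphenol by 4-methoxyphenylacetic acid). The phenol comes from 1,2,3,4-tetramethoxybenzene by formylation and Baeyer–Villiger oxidation.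
- Forward order: rings A and B are bought, the five-membered oxygen ring is closed and silylated, then enlarged to ring C by carbon insertion; the 3-methoxy group is installed last.
- Stereochemistry: the target has no stereocentre; the racemic centres that appear on the way are erased by enolisation and by the ring opening.

Key step: step 6

Remark on the chemistry: the α-bromo ketone, the benzofuranone and the dibromocyclopropane are racemic (the cyclopropane is necessarily cis-fused), so their SMILES carry no stereodescriptors. The silyl group is assumed to leave as the silyl bromide and to be hydrolysed to the silanol on aqueous work-up.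

**Route**

Step 1
Reactants: 1 1,2,3,4-tetramethoxybenzene
Product: 3 2,3,4,5-tetramethoxybenzaldehyde, via aryl iminium salt 2 (not isolated)
Conditions: POCl3, DMF, 0 °C to 80 °C; then H2O, 0 °C to rt
Reagents that add atoms: N,N-dimethylformamide, CN(C)C=O; water, O
Why: Vilsmeier–Haack formylation; the two free ring positions of 1 are equivalent and each has a methoxy group ortho and para to it, so only one aldehyde can result once iminium salt 2 is hydrolysed.

Step 2
Reactants: 3 2,3,4,5-tetramethoxybenzaldehyde
Product: 5 2,3,4,5-tetramethoxyphenol, via aryl formate 4 (not isolated)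
Conditions: mCPBA, CH2Cl2, 0 °C to rt; then Et3N, MeOH, rt
Reagents that add atoms: 3-chloroperbenzoic acid (mCPBA), OOC(=O)c1cccc(Cl)c1
Why: Baeyer–Villiger (Dakin-type) oxidation of an electron-rich benzaldehyde, in which the tetramethoxyaryl group migrates in preference to hydride and the labile formate 4 is then cleaved by mild methanolysis.

Step 3
Reactants: 5 2,3,4,5-tetramethoxyphenol; 6 4-methoxyphenylacetic acid
Product: 8 1-(2-hydroxy-3,4,5,6-tetramethoxyphenyl)-2-(4-methoxyphenyl)ethan-1-one, via difluoroboron chelate 7 (not isolated)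
Conditions: BF3·OEt2 (neat), 85 °C; then H2O, 60 °C
Reagents that add atoms: none
Why: Friedel–Crafts (Fries-type) ortho acylation of a phenol by an arylacetic acid in BF3·OEt2, the standard deoxybenzoin synthesis; the only unsubstituted ring carbon of 5 lies ortho to the hydroxyl, and chelate 7 shields the product until it is hydrolysed.

Step 4
Reactants: 8 1-(2-hydroxy-3,4,5,6-tetramethoxyphenyl)-2-(4-methoxyphenyl)ethan-1-one
Product: 10 4,5,6,7-tetramethoxy-2-(4-methoxyphenyl)-1-benzofuran-3(2H)-one (racemic), via α-bromo ketone 9 (not isolated)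
Conditions: PhNMe3Br3 (1.0 equiv), THF, 0 °C to rt; filter, concentrate; then K2CO3, acetone, rt, under argon
Reagents that add atoms: none
Why: α-bromination of the doubly activated benzylic ketone methylene by a mild tribromide that spares the anisyl ring, then intramolecular Williamson etherification (5-exo-tet) by the neighbouring phenoxide, the usual entry to benzofuran-3(2H)-ones from ortho-hydroxy α-halo ketones; C2 forms racemic and ceases to be a stereocentre in step 5.

Step 5
Reactants: 10 4,5,6,7-tetramethoxy-2-(4-methoxyphenyl)-1-benzofuran-3(2H)-one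
Product: 11 tert-butyl(dimethyl){[4,5,6,7-tetramethoxy-2-(4-methoxyphenyl)-1-benzofuran-3-yl]oxy}silane
Conditions: TBSOTf, Et3N, CH2Cl2, 0 °C, under argon
Reagents that add atoms: tert-butyldimethylsilyl triflate (TBSOTf), CC(C)(C)[Si](C)(C)OS(=O)(=O)C(F)(F)F
Why: silyl enol ether formation with a silyl triflate and an amine base, favoured because the enol tautomer is an aromatic 3-hydroxybenzofuran; the bulky silyl group stores the air-sensitive ketone and should resist tert-butoxide in step 6.

Step 6
Reactants: 11 tert-butyl(dimethyl){[4,5,6,7-tetramethoxy-2-(4-methoxyphenyl)-1-benzofuran-3-yl]oxy}silane; 12 bromoform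
Product: 15 3-bromo-5,6,7,8-tetramethoxy-2-(4-methoxyphenyl)-4H-chromen-4-one, via dibromocyclopropane 13 (not isolated), via 4-silyloxyflavylium bromide 14 (not isolated)
Conditions: KOt-Bu, toluene–hexane, −20 °C to rt (slow addition of 12); then aq. NH4Cl
Reagents that add atoms: none
Why: Proposed new method: dibromocarbene, released from 12 by α-elimination with KOt-Bu, is an electrophilic singlet carbene and should add in a concerted [2+1] manner to the furan C2=C3 bond of 11, the most electron-rich π bond present because it carries the ring oxygen at one end and the silyloxy group at the other, giving the cis-fused dibromocyclopropane 13. In 13 the bond shared by the two rings is flanked by two oxygen donors and the anisyl group, so loss of the endo bromide with concerted disrotatory two-electron opening of that bond (cyclopropyl-to-allyl cation) should occur at or below room temperature and give the aromatic flavylium bromide 14, whose silyl group is then removed by bromide or on work-up to unveil the C4 carbonyl. Ring C is thus closed by expansion of the five-membered ring through carbon insertion, forming C2–C3 and C3–C4 together, and not by a cyclisation; the two stereocentres of 13 vanish in the opening and none is created. The closest known reactions are the dihalocarbene ring expansion of cyclic silyl enol ethers to α-halo enones and the Ciamician–Dennstedt expansion of indoles and benzofurans. Two selectivities are needed: the carbene must take the furan double bond and not an arene, which the doubly oxygenated C2=C3 bond and the fully substituted ring A secure, and the cyclopropane must cleave its internal bond, which the donors on both fusion carbons and the gain of pyrylium aromaticity dictate. A non-polar medium and low temperature are chosen so that carbene capture outruns attack of tert-butoxide on silicon.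

Step 7
Reactants: 15 3-bromo-5,6,7,8-tetramethoxy-2-(4-methoxyphenyl)-4H-chromen-4-one
Product: 16 3-methoxytangeretin (3,5,6,7,8-pentamethoxy-2-(4-methoxyphenyl)-4H-chromen-4-one)
Conditions: CuI (10 mol %), 3,4,7,8-tetramethyl-1,10-phenanthroline (20 mol %), Cs2CO3, MeOH–toluene, 100 °C, sealed tube
Reagents that add atoms: methanol, CO
Why: Ullmann-type C–O coupling of a C(sp2)–Br bond with methanol at phenanthroline-bound monovalent copper, a reaction that bromoflavones tolerate, with the weak carbonate base keeping free methoxide low so that the pyranone is not attacked at C2.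

**Compound list**

1 | 1,2,3,4-tetramethoxybenzene | COc1ccc(OC)c(OC)c1OC | starting material
2 | N,N-dimethyl-(2,3,4,5-tetramethoxyphenyl)methaniminium chloride | COc1cc(C=[N+](C)C)c(OC)c(OC)c1OC.[Cl-] | intermediate (not isolated)
3 | 2,3,4,5-tetramethoxybenzaldehyde | COc1cc(C=O)c(OC)c(OC)c1OC | intermediate
4 | 2,3,4,5-tetramethoxyphenyl formate | COc1cc(OC=O)c(OC)c(OC)c1OC | intermediate (not isolated)
5 | 2,3,4,5-tetramethoxyphenol | COc1cc(O)c(OC)c(OC)c1OC | intermediate
6 | 4-methoxyphenylacetic acid | COc1ccc(CC(=O)O)cc1 | starting material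
7 | difluoroboron chelate of ketone 8 (BF2 bridging the phenolate and carbonyl oxygens) | COc1ccc(CC2=[O+][B-](F)(F)Oc3c(OC)c(OC)c(OC)c(OC)c23)cc1 | intermediate (not isolated)
8 | 1-(2-hydroxy-3,4,5,6-tetramethoxyphenyl)-2-(4-methoxyphenyl)ethan-1-one | COc1ccc(CC(=O)c2c(O)c(OC)c(OC)c(OC)c2OC)cc1 | intermediate
9 | 2-bromo-1-(2-hydroxy-3,4,5,6-tetramethoxyphenyl)-2-(4-methoxyphenyl)ethan-1-one (racemic) | COc1ccc(C(Br)C(=O)c2c(O)c(OC)c(OC)c(OC)c2OC)cc1 | intermediate (not isolated)
10 | 4,5,6,7-tetramethoxy-2-(4-methoxyphenyl)-1-benzofuran-3(2H)-one (racemic) | COc1ccc(C2Oc3c(OC)c(OC)c(OC)c(OC)c3C2=O)cc1 | intermediate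
11 | tert-butyl(dimethyl){[4,5,6,7-tetramethoxy-2-(4-methoxyphenyl)-1-benzofuran-3-yl]oxy}silane | COc1ccc(-c2oc3c(OC)c(OC)c(OC)c(OC)c3c2O[Si](C)(C)C(C)(C)C)cc1 | intermediate
12 | bromoform | BrC(Br)Br | starting material
13 | 1,1-dibromo-6b-[(tert-butyldimethylsilyl)oxy]-3,4,5,6-tetramethoxy-1a-(4-methoxyphenyl)-1a,6b-dihydro-1H-cyclopropa[b][1]benzofuran (racemic, cis-fused) | COc1ccc(C23Oc4c(OC)c(OC)c(OC)c(OC)c4C2(O[Si](C)(C)C(C)(C)C)C3(Br)Br)cc1 | intermediate (not isolated)
14 | 3-bromo-4-[(tert-butyldimethylsilyl)oxy]-5,6,7,8-tetramethoxy-2-(4-methoxyphenyl)chromenylium bromide | COc1ccc(-c2[o+]c3c(OC)c(OC)c(OC)c(OC)c3c(O[Si](C)(C)C(C)(C)C)c2Br)cc1.[Br-] | intermediate (not isolated)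
15 | 3-bromo-5,6,7,8-tetramethoxy-2-(4-methoxyphenyl)-4H-chromen-4-one | COc1ccc(-c2oc3c(OC)c(OC)c(OC)c(OC)c3c(=O)c2Br)cc1 | intermediate
16 | 3-methoxytangeretin (3,5,6,7,8-pentamethoxy-2-(4-methoxyphenyl)-4H-chromen-4-one) | COc1ccc(-c2oc3c(OC)c(OC)c(OC)c(OC)c3c(=O)c2OC)cc1 | target

**Count and risks**

Total step count: 7. Longest linear sequence: 7 steps (1 to 16); 6 and 12 enter as bought.

Steps most likely to fail:

1. Step 6. tert-Butoxide may strip the silyl group before the carbene is captured, after which the enolate is alkylated at carbon instead of being cyclopropanated. The crowded tetrasubstituted double bond may also react too slowly, or tribromomethanide may add to the flavylium ion. The fallback uses known chemistry only and sets out from phenol 5. Acylation with acetic acid in BF3·OEt2 gives 1-(2-hydroxy-3,4,5,6-tetramethoxyphenyl)ethan-1-one F1. Esterification with 4-methoxybenzoyl chloride in pyridine gives 2-acetyl-3,4,5,6-tetramethoxyphenyl 4-methoxybenzoate F2. Baker–Venkataraman rearrangement (KOH, pyridine, 50 °C) then gives 1-(2-hydroxy-3,4,5,6-tetramethoxyphenyl)-3-(4-methoxyphenyl)propane-1,3-dione F3. Finally CuBr2 in hot EtOAc–CHCl3 brominates the central carbon and brings about cyclodehydration in the same flask. This returns to the route at 15, before step 7.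

2. Step 7. Methoxide may add at C2 and open the pyranone, or the C–Br bond may be reduced faster than it couples. The fallback sets out from 15 and makes C3 the nucleophilic partner, so that no alkoxide is heated with the chromone. Miyaura borylation (B2pin2, PdCl2(dppf), KOAc, dioxane, 80 °C) should give 5,6,7,8-tetramethoxy-2-(4-methoxyphenyl)-3-(4,4,5,5-tetramethyl-1,3,2-dioxaborolan-2-yl)-4H-chromen-4-one F4. Oxidation with H2O2 in buffered aqueous THF at 0 °C gives 3-hydroxy-5,6,7,8-tetramethoxy-2-(4-methoxyphenyl)-4H-chromen-4-one F5. O-Methylation with MeI and K2CO3 in acetone then returns to the route at 16.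

3. Step 4. A second bromination at C2 may follow ring closure, electrophilic bromine may attack the anisyl ring, and the benzofuranone may autoxidise at C2 during handling. The fallback sets out from 8 and avoids electrophilic bromine altogether. Regitz diazo transfer (4-acetamidobenzenesulfonyl azide, DBU, MeCN) gives 2-diazo-1-(2-hydroxy-3,4,5,6-tetramethoxyphenyl)-2-(4-methoxyphenyl)ethan-1-one F6. Intramolecular O–H insertion of the phenol into the carbenoid formed with Rh2(OAc)4 (CH2Cl2, rt, argon) closes the furanone and returns to the route at 10, before step 5.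

**Further compounds**

F1 | step 6 | 1-(2-hydroxy-3,4,5,6-tetramethoxyphenyl)ethan-1-one | CC(=O)c1c(O)c(OC)c(OC)c(OC)c1OC
F2 | step 6 | 2-acetyl-3,4,5,6-tetramethoxyphenyl 4-methoxybenzoate | COc1ccc(C(=O)Oc2c(OC)c(OC)c(OC)c(OC)c2C(C)=O)cc1
F3 | step 6 | 1-(2-hydroxy-3,4,5,6-tetramethoxyphenyl)-3-(4-methoxyphenyl)propane-1,3-dione | COc1ccc(C(=O)CC(=O)c2c(O)c(OC)c(OC)c(OC)c2OC)cc1
F4 | step 7 | 5,6,7,8-tetramethoxy-2-(4-methoxyphenyl)-3-(4,4,5,5-tetramethyl-1,3,2-dioxaborolan-2-yl)-4H-chromen-4-one | COc1ccc(-c2oc3c(OC)c(OC)c(OC)c(OC)c3c(=O)c2B4OC(C)(C)C(C)(C)O4)cc1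
F5 | step 7 | 3-hydroxy-5,6,7,8-tetramethoxy-2-(4-methoxyphenyl)-4H-chromen-4-one | COc1ccc(-c2oc3c(OC)c(OC)c(OC)c(OC)c3c(=O)c2O)cc1
F6 | step 4 | 2-diazo-1-(2-hydroxy-3,4,5,6-tetramethoxyphenyl)-2-(4-methoxyphenyl)ethan-1-one | COc1ccc(C(=[N+]=[N-])C(=O)c2c(O)c(OC)c(OC)c(OC)c2OC)cc1
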